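**Retrosynthetic overview**

1. Feature: ring B carries a (2R)-2-(2-hydroxypropan-2-yl)-2,3-dihydrofuran (O1, C2, C3, fused at C3a/C7a), a constitutional isomer of a 2,2-dimethylchroman-3-ol. The chromanol is made enantioselectively and then contracted.
2. Target ⇒ O7-demethylation and MOM removal on ring A ⇒ C4–prenyl bond (Negishi at the aryl bromide) ⇒ C5–CH2 bond (alkyl Negishi at the aryl iodide with a ring A 3-arylpropylzinc iodide) ⇒ iodination at C5.
3. Dihydrobenzofuran carbinol ⇒ (S)-chroman-3-yl mesylate (O1 participation, inversion) ⇒ (S)-chroman-3-ol ⇒ (3S,4S)-chromene oxide (Jacobsen) ⇒ 5-bromo-8-methoxy-2,2-dimethylchromene ⇒ propargyl ether of 5-bromo-2-methoxyphenol.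
4. Ring A fragment ⇒ aromatic Claisen rearrangement of a 4-O-prenyl ether (sets the 1,1-dimethylallyl group) on a 3-arylpropanoate built from 2,4-dihydroxybenzaldehyde by olefination and conjugate reduction.
5. Ring order: both benzene rings are bought; pyran ring (step 2), oxirane (step 3, opened in step 4), then the dihydrofuran ring by contraction of the pyran (step 6).

Key step: step 6

Remark: ring B is numbered as a 2,3-dihydrobenzofuran (O1, C2, C3, C3a, C4–C7, C7a). The (S,S)-Jacobsen catalyst is assumed to give the (3S,4S)-epoxide with this chromene, as it does with other 2,2-dimethylchromenes.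

**Route**

Step 1
Reactants: 1 5-bromo-2-methoxyphenol; 2 3-chloro-3-methylbut-1-yne
Product: 3 4-bromo-1-methoxy-2-[(2-methylbut-3-yn-2-yl)oxy]benzene
Conditions: K2CO3, KI, CuI (cat.), acetone, 60 °C
Reagents that add atoms: none
Why: Copper-assisted O-alkylation of the phenoxide by the tertiary propargylic chloride (propargyl etherification) is the standard entry to aryl 1,1-dimethylpropargyl ethers, and the phenol oxygen is the only nucleophile present.

Step 2
Reactants: 3 4-bromo-1-methoxy-2-[(2-methylbut-3-yn-2-yl)oxy]benzene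
Product: 6 5-bromo-8-methoxy-2,2-dimethyl-2H-chromene, via allenylphenol 4 (not isolated), via quinone methide 5 (not isolated)
Conditions: N,N-diethylaniline, 190 °C
Reagents that add atoms: none
Why: Thermal aromatic propargyl Claisen rearrangement to C3 of 3, the only free ortho carbon (next to bromine), gives 4, whose 1,5-hydrogen shift to 5 and oxa-6π electrocyclisation close the pyran ring, so bromine ends at C5 and methoxy at C8 of the chromene.

Step 3
Reactants: 6 5-bromo-8-methoxy-2,2-dimethyl-2H-chromene
Product: 7 (3S,4S)-5-bromo-3,4-epoxy-8-methoxy-2,2-dimethylchromane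
Conditions: (S,S)-Jacobsen catalyst, [(S,S)-N,N'-bis(3,5-di-tert-butylsalicylidene)cyclohexane-1,2-diaminato]MnCl (trivalent manganese, 4 mol %), 4-phenylpyridine N-oxide, aq NaOCl (pH 11.3), CH2Cl2, 0 °C
Reagents that add atoms: sodium hypochlorite, [Na+].[O-]Cl
Why: Jacobsen–Katsuki epoxidation, for which cis-disubstituted 2,2-dimethylchromenes are among the best substrates, should deliver oxygen under control of the (S,S)-catalyst to the face that gives the (3S,4S)-epoxide and so fix the C3 configuration that is carried to the target.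

Step 4
Reactants: 7 (3S,4S)-5-bromo-3,4-epoxy-8-methoxy-2,2-dimethylchromane
Product: 8 (S)-5-bromo-8-methoxy-2,2-dimethylchroman-3-ol
Conditions: LiEt3BH, THF, 0 °C to rt; then H2O
Reagents that add atoms: none
Why: SN2 hydride opening of the epoxide by Super-Hydride should occur at the benzylic C4, because C3 is neopentyl-like next to the gem-dimethyl carbon, so the C3–O bond is untouched and the (S)-alcohol forms without loss of enantiopurity while aryl bromide and methyl ether stay inert.

Step 5
Reactants: 8 (S)-5-bromo-8-methoxy-2,2-dimethylchroman-3-ol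
Product: 9 (S)-5-bromo-8-methoxy-2,2-dimethylchroman-3-yl methanesulfonate
Conditions: MsCl, Et3N, CH2Cl2, 0 °C
Reagents that add atoms: methanesulfonyl chloride, CS(=O)(=O)Cl
Why: Standard sulfonylation of a secondary alcohol (mesylation via sulfene) proceeds with retention because the C3–O bond is not broken.

Step 6
Reactants: 9 (S)-5-bromo-8-methoxy-2,2-dimethylchroman-3-yl methanesulfonate
Product: 11 (R)-2-(4-bromo-7-methoxy-2,3-dihydrobenzofuran-2-yl)propan-2-ol, via epoxonium mesylate 10 (not isolated)
Conditions: NaHCO3, HFIP–H2O (1:1), 60 °C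
Reagents that add atoms: water, O
Why: In the half-chair conformer with the mesylate pseudo-equatorial the C3–OMs bond is antiperiplanar to the C2–O1 bond, so on ionisation the ring oxygen bridges to C3 from the back and expels mesylate with inversion to give the bicyclic epoxonium (O-aryl oxiranium) ion 10, which water opens at the tertiary CMe2 carbon, so that the new O1–C(H) bond and the tertiary C–OH bond replace the old O1–CMe2 bond and the pyran has contracted to the dihydrofuran. The closest known reaction type is the solvolytic ring contraction of 3-sulfonyloxy-2,2-dimethylchromans to 2-(2-hydroxypropan-2-yl)-2,3-dihydrobenzofurans by neighbouring-group participation of the ether oxygen. The five-membered ring O1–C2–C3–C3a–C7a is closed in the 3-exo-tet attack of O1 on the carbinol carbon, which at the same time forms the transient three-membered ring that water then cleaves. The single stereocentre is substrate-controlled: the configuration set by the Jacobsen catalyst is transferred with one inversion, (S)-mesylate to (R)-dihydrofuran, because the carbinol carbon never becomes a free cation. The step needs O1 migration to outrun E2 loss of a benzylic C4–H and migration of the aryl carbon, and needs opening of 10 at the tertiary instead of the secondary carbon without proton loss to an isopropenyl group. The gem-dimethyl group (O1 shift unveils a tertiary cationic centre, aryl shift only a primary one), the absence of an anti C4–H in the reactive conformer and the weakly basic, strongly ionising, water-rich medium should secure this.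

Step 7
Reactants: 11 (R)-2-(4-bromo-7-methoxy-2,3-dihydrobenzofuran-2-yl)propan-2-ol
Product: 12 (R)-2-(4-bromo-5-iodo-7-methoxy-2,3-dihydrobenzofuran-2-yl)propan-2-ol
Conditions: NIS, TFA (20 mol %), MeCN, rt
Reagents that add atoms: N-iodosuccinimide, O=C1CCC(=O)N1I
Why: Electrophilic aromatic iodination with acid-activated NIS should go to C5, para to the ring oxygen O1 (the veratrole-type 4-position next to bromine, as in the 4,5-dihalogenation of 4-bromoveratrole), whereas C6 is only ortho to methoxy and meta to O1.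

Step 8
Reactants: 13 2,4-dihydroxybenzaldehyde; 14 prenyl bromide (1-bromo-3-methylbut-2-ene)
Product: 15 2-hydroxy-4-[(3-methylbut-2-en-1-yl)oxy]benzaldehyde
Conditions: K2CO3 (1 equiv), acetone, rt
Reagents that add atoms: none
Why: Williamson etherification is selective for the 4-hydroxyl, the more acidic and more nucleophilic phenol, because the 2-hydroxyl is held in a hydrogen bond to the aldehyde.

Step 9
Reactants: 15 2-hydroxy-4-[(3-methylbut-2-en-1-yl)oxy]benzaldehyde
Product: 16 2-(methoxymethoxy)-4-[(3-methylbut-2-en-1-yl)oxy]benzaldehyde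
Conditions: MOMCl, i-Pr2NEt, CH2Cl2, 0 °C to rt
Reagents that add atoms: chloromethyl methyl ether, COCCl
Why: Standard MOM protection (O-alkylation of the phenol) removes the acidic proton before the olefination and makes the ring position between the two oxygens the more hindered ortho site for the later Claisen step.

Step 10
Reactants: 16 2-(methoxymethoxy)-4-[(3-methylbut-2-en-1-yl)oxy]benzaldehyde
Product: 17 methyl (E)-3-{2-(methoxymethoxy)-4-[(3-methylbut-2-en-1-yl)oxy]phenyl}prop-2-enoate
Conditions: (MeO)2P(O)CH2CO2Me, NaH, THF, 0 °C to rt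
Reagents that add atoms: trimethyl phosphonoacetate, COC(=O)CP(=O)(OC)OC
Why: Horner–Wadsworth–Emmons olefination with a stabilised phosphonate anion gives the (E)-cinnamate.

Step 11
Reactants: 17 methyl (E)-3-{2-(methoxymethoxy)-4-[(3-methylbut-2-en-1-yl)oxy]phenyl}prop-2-enoate
Product: 18 methyl 3-{2-(methoxymethoxy)-4-[(3-methylbut-2-en-1-yl)oxy]phenyl}propanoate
Conditions: Mg turnings, MeOH, 0 °C to rt
Reagents that add atoms: none
Why: Dissolving-metal conjugate reduction (Mg in MeOH) acts by single-electron transfer only on the aryl-conjugated enoate, so the isolated trisubstituted alkene of the prenyl ether, the acetal and the ester should survive.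

Step 12
Reactants: 18 methyl 3-{2-(methoxymethoxy)-4-[(3-methylbut-2-en-1-yl)oxy]phenyl}propanoate
Product: 19 methyl 3-[4-hydroxy-2-(methoxymethoxy)-5-(2-methylbut-3-en-2-yl)phenyl]propanoate
Conditions: N,N-diethylaniline, 190 °C
Reagents that add atoms: none
Why: Aromatic Claisen rearrangement of the aryl prenyl ether delivers the allyl unit with allylic inversion as the 1,1-dimethylallyl group to the free ortho carbon C5, the position between the two oxygens being too crowded to accept a new quaternary centre, and gives the phenol.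

Step 13
Reactants: 19 methyl 3-[4-hydroxy-2-(methoxymethoxy)-5-(2-methylbut-3-en-2-yl)phenyl]propanoate
Product: 20 methyl 3-[2,4-bis(methoxymethoxy)-5-(2-methylbut-3-en-2-yl)phenyl]propanoate
Conditions: NaH, MOMCl, DMF, 0 °C
Reagents that add atoms: chloromethyl methyl ether, COCCl
Why: Williamson-type MOM protection through the sodium phenoxide overcomes the hindrance of the ortho tertiary alkyl group.

Step 14
Reactants: 20 methyl 3-[2,4-bis(methoxymethoxy)-5-(2-methylbut-3-en-2-yl)phenyl]propanoate
Product: 21 3-[2,4-bis(methoxymethoxy)-5-(2-methylbut-3-en-2-yl)phenyl]propan-1-ol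
Conditions: LiAlH4, THF, 0 °C; then H2O
Reagents that add atoms: none
Why: Hydride reduction of the ester to the primary alcohol by LiAlH4 leaves alkenes and acetals untouched.

Step 15
Reactants: 21 3-[2,4-bis(methoxymethoxy)-5-(2-methylbut-3-en-2-yl)phenyl]propan-1-ol
Product: 22 1-(3-iodopropyl)-2,4-bis(methoxymethoxy)-5-(2-methylbut-3-en-2-yl)benzene
Conditions: I2, PPh3, imidazole, CH2Cl2, 0 °C to rt
Reagents that add atoms: iodine, II
Why: Appel-type iodination converts the primary alcohol into the iodide by SN2 displacement of the oxyphosphonium group under imidazole-buffered conditions that MOM ethers and alkenes tolerate.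

Step 16
Reactants: 22 1-(3-iodopropyl)-2,4-bis(methoxymethoxy)-5-(2-methylbut-3-en-2-yl)benzene
Product: 23 {3-[2,4-bis(methoxymethoxy)-5-(2-methylbut-3-en-2-yl)phenyl]propyl}zinc iodide (THF solution, used directly)
Conditions: Zn dust (activated with BrCH2CH2Br and TMSCl), LiCl, THF, 40 °C
Reagents that add atoms: zinc, [Zn]
Why: Direct oxidative insertion of LiCl-activated zinc into the primary C–I bond gives the alkylzinc iodide and tolerates acetals and alkenes.

Step 17
Reactants: 12 (R)-2-(4-bromo-5-iodo-7-methoxy-2,3-dihydrobenzofuran-2-yl)propan-2-ol; 23 {3-[2,4-bis(methoxymethoxy)-5-(2-methylbut-3-en-2-yl)phenyl]propyl}zinc iodide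
Product: 24 2-[(2R)-5-{3-[2,4-bis(methoxymethoxy)-5-(2-methylbut-3-en-2-yl)phenyl]propyl}-4-bromo-7-methoxy-2,3-dihydro-1-benzofuran-2-yl]propan-2-ol
Conditions: Pd(dppf)Cl2 (5 mol %), 23 (1.6 equiv), THF, 40 °C
Reagents that add atoms: none
Why: Negishi sp3–sp2 cross-coupling should be selective because zerovalent palladium inserts into the C–I bond far faster than into the neighbouring C–Br bond, the wide bite angle of dppf favours reductive elimination over β-hydride elimination, and the alkylzinc reagent tolerates the hindered tertiary alcohol.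

Step 18
Reactants: 14 prenyl bromide
Product: 25 (3-methylbut-2-en-1-yl)zinc bromide (THF solution, used directly)
Conditions: Zn dust, LiCl, THF, 0 °C
Reagents that add atoms: zinc, [Zn]
Why: Oxidative insertion of zinc into the allylic C–Br bond at low temperature gives the allylzinc bromide and limits Wurtz homocoupling.

Step 19
Reactants: 24 (the aryl bromide); 25 (3-methylbut-2-en-1-yl)zinc bromide
Product: 26 2-[(2R)-5-{3-[2,4-bis(methoxymethoxy)-5-(2-methylbut-3-en-2-yl)phenyl]propyl}-7-methoxy-4-(3-methylbut-2-en-1-yl)-2,3-dihydro-1-benzofuran-2-yl]propan-2-ol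
Conditions: Pd(OAc)2 (3 mol %), CPhos (6 mol %), 25 (3 equiv), THF, rt
Reagents that add atoms: none
Why: Negishi allyl–aryl cross-coupling with the bulky biarylphosphine CPhos should activate the hindered, electron-rich bromide and reductively eliminate from the less substituted allyl terminus to give the linear prenyl arene, the excess reagent covering any quench by the tertiary hydroxyl.

Step 20
Reactants: 26 (the bis-MOM ether)
Product: 27 4-{3-[(2R)-2-(2-hydroxypropan-2-yl)-7-methoxy-4-(3-methylbut-2-en-1-yl)-2,3-dihydro-1-benzofuran-5-yl]propyl}-6-(2-methylbut-3-en-2-yl)benzene-1,3-diol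
Conditions: HCl (1 M in MeOH), 35 °C
Reagents that add atoms: none
Why: Acid-catalysed acetal exchange (methanolysis of the aryl MOM ethers) should free both ring A phenols under conditions mild enough for the prenyl group, the 1,1-dimethylallyl group and the tertiary alcohol, and it leaves the aryl methyl ether untouched.

Step 21
Reactants: 27 (the O7-methyl ether)
Product: 28 4-{3-[(2R)-7-hydroxy-2-(2-hydroxypropan-2-yl)-4-(3-methylbut-2-en-1-yl)-2,3-dihydro-1-benzofuran-5-yl]propyl}-6-(2-methylbut-3-en-2-yl)benzene-1,3-diol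
Conditions: NaSEt (excess), DMF, 120 °C, argon; then aq HCl to pH 5
Reagents that add atoms: none
Why: Nucleophilic demethylation by SN2 attack of ethanethiolate on the only O-methyl group releases the C7 phenoxide without acid, so the alkenes, the tertiary alcohol and the stereocentre should not be affected.

**Compound list**

1 | 5-bromo-2-methoxyphenol | COc1ccc(Br)cc1O | starting material
2 | 3-chloro-3-methylbut-1-yne | C#CC(C)(C)Cl | starting material
3 | 4-bromo-1-methoxy-2-[(2-methylbut-3-yn-2-yl)oxy]benzene | COc1ccc(Br)cc1OC(C)(C)C#C | intermediate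
4 | 3-bromo-6-methoxy-2-(3-methylbuta-1,2-dien-1-yl)phenol | COc1ccc(Br)c(C=C=C(C)C)c1O | intermediate
5 | 5-bromo-2-methoxy-6-(3-methylbut-2-en-1-ylidene)cyclohexa-2,4-dien-1-one | O=C1C(OC)=CC=C(Br)C1=CC=C(C)C | intermediate
6 | 5-bromo-8-methoxy-2,2-dimethyl-2H-chromene | Brc1ccc(OC)c2c1C=CC(C)(C)O2 | intermediate
7 | (3S,4S)-5-bromo-3,4-epoxy-8-methoxy-2,2-dimethylchromane | Brc1ccc(OC)c2c1[C@@H]1O[C@@H]1C(C)(C)O2 | intermediate
8 | (S)-5-bromo-8-methoxy-2,2-dimethylchroman-3-ol | Brc1ccc(OC)c2c1C[C@H](O)C(C)(C)O2 | intermediate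
9 | (S)-5-bromo-8-methoxy-2,2-dimethylchroman-3-yl methanesulfonate | Brc1ccc(OC)c2c1C[C@H](OS(C)(=O)=O)C(C)(C)O2 | intermediate
10 | epoxonium ion (O1 bridging the CMe2 carbon and the former C3, R at that carbon), mesylate salt | Brc1ccc(OC)c2c1C[C@@H]1C(C)(C)[O+]21.CS(=O)(=O)[O-] | intermediate
11 | (R)-2-(4-bromo-7-methoxy-2,3-dihydrobenzofuran-2-yl)propan-2-ol | Brc1ccc(OC)c2c1C[C@H](C(C)(C)O)O2 | intermediate
12 | (R)-2-(4-bromo-5-iodo-7-methoxy-2,3-dihydrobenzofuran-2-yl)propan-2-ol | Brc1c(I)cc(OC)c2c1C[C@H](C(C)(C)O)O2 | intermediate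
13 | 2,4-dihydroxybenzaldehyde | O=Cc1ccc(O)cc1O | starting material
14 | prenyl bromide | CC(C)=CCBr | starting material
15 | 2-hydroxy-4-[(3-methylbut-2-en-1-yl)oxy]benzaldehyde | O=Cc1ccc(OCC=C(C)C)cc1O | intermediate
16 | 2-(methoxymethoxy)-4-[(3-methylbut-2-en-1-yl)oxy]benzaldehyde | O=Cc1ccc(OCC=C(C)C)cc1OCOC | intermediate
17 | methyl (E)-3-{2-(methoxymethoxy)-4-[(3-methylbut-2-en-1-yl)oxy]phenyl}prop-2-enoate | COC(=O)/C=C/c1ccc(OCC=C(C)C)cc1OCOC | intermediate
18 | methyl 3-{2-(methoxymethoxy)-4-[(3-methylbut-2-en-1-yl)oxy]phenyl}propanoate | COC(=O)CCc1ccc(OCC=C(C)C)cc1OCOC | intermediate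
19 | methyl 3-[4-hydroxy-2-(methoxymethoxy)-5-(2-methylbut-3-en-2-yl)phenyl]propanoate | COC(=O)CCc1cc(C(C)(C)C=C)c(O)cc1OCOC | intermediate
20 | methyl 3-[2,4-bis(methoxymethoxy)-5-(2-methylbut-3-en-2-yl)phenyl]propanoate | COC(=O)CCc1cc(C(C)(C)C=C)c(OCOC)cc1OCOC | intermediate
21 | 3-[2,4-bis(methoxymethoxy)-5-(2-methylbut-3-en-2-yl)phenyl]propan-1-ol | OCCCc1cc(C(C)(C)C=C)c(OCOC)cc1OCOC | intermediate
22 | 1-(3-iodopropyl)-2,4-bis(methoxymethoxy)-5-(2-methylbut-3-en-2-yl)benzene | ICCCc1cc(C(C)(C)C=C)c(OCOC)cc1OCOC | intermediate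
23 | {3-[2,4-bis(methoxymethoxy)-5-(2-methylbut-3-en-2-yl)phenyl]propyl}zinc iodide | I[Zn]CCCc1cc(C(C)(C)C=C)c(OCOC)cc1OCOC | intermediate
24 | 2-[(2R)-5-{3-[2,4-bis(methoxymethoxy)-5-(2-methylbut-3-en-2-yl)phenyl]propyl}-4-bromo-7-methoxy-2,3-dihydro-1-benzofuran-2-yl]propan-2-ol | C=CC(C)(C)c1cc(CCCc2cc(OC)c3c(c2Br)C[C@H](C(C)(C)O)O3)c(OCOC)cc1OCOC | intermediate
25 | (3-methylbut-2-en-1-yl)zinc bromide | CC(C)=CC[Zn]Br | intermediate
26 | 2-[(2R)-5-{3-[2,4-bis(methoxymethoxy)-5-(2-methylbut-3-en-2-yl)phenyl]propyl}-7-methoxy-4-(3-methylbut-2-en-1-yl)-2,3-dihydro-1-benzofuran-2-yl]propan-2-ol | C=CC(C)(C)c1cc(CCCc2cc(OC)c3c(c2CC=C(C)C)C[C@H](C(C)(C)O)O3)c(OCOC)cc1OCOC | intermediate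
27 | 4-{3-[(2R)-2-(2-hydroxypropan-2-yl)-7-methoxy-4-(3-methylbut-2-en-1-yl)-2,3-dihydro-1-benzofuran-5-yl]propyl}-6-(2-methylbut-3-en-2-yl)benzene-1,3-diol | C=CC(C)(C)c1cc(CCCc2cc(OC)c3c(c2CC=C(C)C)C[C@H](C(C)(C)O)O3)c(O)cc1O | intermediate
28 | 4-{3-[(2R)-7-hydroxy-2-(2-hydroxypropan-2-yl)-4-(3-methylbut-2-en-1-yl)-2,3-dihydro-1-benzofuran-5-yl]propyl}-6-(2-methylbut-3-en-2-yl)benzene-1,3-diol | C=CC(C)(C)c1cc(CCCc2cc(O)c3c(c2CC=C(C)C)C[C@H](C(C)(C)O)O3)c(O)cc1O | target

**Step count and risks**

Total step count: 21. Longest linear sequence: 13 steps (steps 8–17, 19, 20, 21, from 2,4-dihydroxybenzaldehyde). The ring B line is 11 steps (steps 1–7, 17, 19, 20, 21).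

Steps most likely to fail:

Step 6. Ionisation of the mesylate may proceed without oxygen participation (E2 loss of a benzylic hydrogen toward the chromene). After ring contraction, proton loss from the tertiary cationic carbon may give an isopropenyl group, or water may capture the epoxonium ion at the secondary carbon. The fallback sets out from 3 and comes back at 11, and it builds the same ring by phenoxide opening of an epoxide instead of by ring contraction. Semi-hydrogenation of the alkyne of 3 (H2, Pd/CaCO3 poisoned with Pb(OAc)2, quinoline) should give 4-bromo-1-methoxy-2-[(2-methylbut-3-en-2-yl)oxy]benzene F1. Its aromatic Claisen rearrangement (toluene, 110 °C) to the single free ortho carbon should give 3-bromo-6-methoxy-2-(3-methylbut-2-en-1-yl)phenol F2. Silylation (TBSCl, imidazole, DMF) gives tert-butyl[3-bromo-6-methoxy-2-(3-methylbut-2-en-1-yl)phenoxy]dimethylsilane F3. Shi epoxidation with the enantiomer of the D-fructose-derived ketone (Oxone, KHSO5, K2CO3 buffer, MeCN–H2O, 0 °C) should give tert-butyl{3-bromo-2-[((2S)-3,3-dimethyloxiran-2-yl)methyl]-6-methoxyphenoxy}dimethylsilane F4. Bu4NF in THF then frees the phenoxide, which opens the epoxide at its secondary carbon in a 5-exo-tet closure with inversion to give 11.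

Step 12. The [3,3] shift may show poor regiocontrol between the two ortho positions, the product may isomerise further at 190 °C (abnormal Claisen), or the prenyl group may be lost as isoprene. The fallback sets out from 13 and comes back at 20, and it installs the 1,1-dimethylallyl group by cross-coupling instead of by sigmatropic shift. Bromination of 13 (NBS, MeCN, 0 °C) para to the 2-hydroxyl should give 5-bromo-2,4-dihydroxybenzaldehyde F5. Double MOM protection (MOMCl, i-Pr2NEt) gives 5-bromo-2,4-bis(methoxymethoxy)benzaldehyde F6. γ-Selective Suzuki–Miyaura coupling with 3-methylbut-2-enylboronic acid pinacol ester (Pd(OAc)2, a bulky biarylphosphine tuned for branched selectivity, K3PO4, aq THF) should give 2,4-bis(methoxymethoxy)-5-(2-methylbut-3-en-2-yl)benzaldehyde F7. Horner–Wadsworth–Emmons olefination as in step 10 gives methyl (E)-3-[2,4-bis(methoxymethoxy)-5-(2-methylbut-3-en-2-yl)phenyl]prop-2-enoate F8. Mg in MeOH as in step 11 then gives 20.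

Step 19. Oxidative addition at the di-ortho-substituted, electron-rich bromide may be sluggish, so that protodebromination or loss of linear selectivity (attack through the substituted allyl terminus) takes over. The fallback sets out from 24 and comes back at 27, and it replaces the palladium catalysis by halogen–lithium exchange and copper-mediated allylation. Silylation of the tertiary hydroxyl (TMSCl, imidazole, DMF) should give {[2-((2R)-5-{3-[2,4-bis(methoxymethoxy)-5-(2-methylbut-3-en-2-yl)phenyl]propyl}-4-bromo-7-methoxy-2,3-dihydro-1-benzofuran-2-yl)propan-2-yl]oxy}trimethylsilane F9. Bromine–lithium exchange (t-BuLi, 2 equiv, THF, −78 °C), transmetalation with CuBr·SMe2 and alkylation with prenyl bromide 14 should give {[2-((2R)-5-{3-[2,4-bis(methoxymethoxy)-5-(2-methylbut-3-en-2-yl)phenyl]propyl}-7-methoxy-4-(3-methylbut-2-en-1-yl)-2,3-dihydro-1-benzofuran-2-yl)propan-2-yl]oxy}trimethylsilane F10. The conditions of step 20 then remove the silyl ether together with both MOM groups to give 27.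

**Further compounds**

F1 | step 6 | 4-bromo-1-methoxy-2-[(2-methylbut-3-en-2-yl)oxy]benzene | COc1ccc(Br)cc1OC(C)(C)C=C
F2 | step 6 | 3-bromo-6-methoxy-2-(3-methylbut-2-en-1-yl)phenol | COc1ccc(Br)c(CC=C(C)C)c1O
F3 | step 6 | tert-butyl[3-bromo-6-methoxy-2-(3-methylbut-2-en-1-yl)phenoxy]dimethylsilane | COc1ccc(Br)c(CC=C(C)C)c1O[Si](C)(C)C(C)(C)C
F4 | step 6 | tert-butyl{3-bromo-2-[((2S)-3,3-dimethyloxiran-2-yl)methyl]-6-methoxyphenoxy}dimethylsilane | COc1ccc(Br)c(C[C@@H]2OC2(C)C)c1O[Si](C)(C)C(C)(C)C
F5 | step 12 | 5-bromo-2,4-dihydroxybenzaldehyde | O=Cc1cc(Br)c(O)cc1O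
F6 | step 12 | 5-bromo-2,4-bis(methoxymethoxy)benzaldehyde | O=Cc1cc(Br)c(OCOC)cc1OCOC
F7 | step 12 | 2,4-bis(methoxymethoxy)-5-(2-methylbut-3-en-2-yl)benzaldehyde | O=Cc1cc(C(C)(C)C=C)c(OCOC)cc1OCOC
F8 | step 12 | methyl (E)-3-[2,4-bis(methoxymethoxy)-5-(2-methylbut-3-en-2-yl)phenyl]prop-2-enoate | COC(=O)/C=C/c1cc(C(C)(C)C=C)c(OCOC)cc1OCOC
F9 | step 19 | {[2-((2R)-5-{3-[2,4-bis(methoxymethoxy)-5-(2-methylbut-3-en-2-yl)phenyl]propyl}-4-bromo-7-methoxy-2,3-dihydro-1-benzofuran-2-yl)propan-2-yl]oxy}trimethylsilane | C=CC(C)(C)c1cc(CCCc2cc(OC)c3c(c2Br)C[C@H](C(C)(C)O[Si](C)(C)C)O3)c(OCOC)cc1OCOC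
F10 | step 19 | {[2-((2R)-5-{3-[2,4-bis(methoxymethoxy)-5-(2-methylbut-3-en-2-yl)phenyl]propyl}-7-methoxy-4-(3-methylbut-2-en-1-yl)-2,3-dihydro-1-benzofuran-2-yl)propan-2-yl]oxy}trimethylsilane | C=CC(C)(C)c1cc(CCCc2cc(OC)c3c(c2CC=C(C)C)C[C@H](C(C)(C)O[Si](C)(C)C)O3)c(OCOC)cc1OCOC
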